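**Retrosynthetic overview**

1. Ring A, counted from the carboxyl carbon (C1 CO2H, C2 OMe, C3 prenyl, C4 OH, C5 prenyl, C6 CH2CH2Ar), has the pattern of an orsellinate-type tetraketide grown from a dihydro-p-coumaroyl starter: oxygen on C2 and C4, the carboxyl kept on C1, and both prenyl groups on carbons that were active methylenes between chain carbonyls. The route rests on this.
2. The target comes from a resorcylate carrying three silicon-based protecting groups: SEM on the free 4-OH, methylation of the chelated 2-OH, then one fluoride treatment.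
3. Ring A comes from an open-chain 4,6-diprenyl-3,5,7-trioxononanoate by aldol closure of chain C2 onto the C7 ketone (ring bond C1–C6), dehydration and enolization.
4. The trioxo ester comes from a diketo-dioxinone by thermolysis and ketene capture; the diketo-dioxinone comes from prenylated trimethyldioxinone by two Claisen-type acylations, so both prenyl groups arrive inside building blocks.
5. Ring B is bought with phloretic acid; ring A is the only ring formed (step 8).

Key step: step 8

Assumption: compounds 8 and 14–18 and the fallback aldols are handled as mixtures of diastereomers and keto–enol tautomers and drawn as keto forms without configuration, because each of these centres ends as an sp2 carbon of ring A; the target has no stereocentre.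

**Route**

Step 1
Reactants: 1 2,2,6-trimethyl-4H-1,3-dioxin-4-one; 2 prenyl bromide (1-bromo-3-methylbut-2-ene)
Product: 4 2,2-dimethyl-6-(4-methylpent-3-en-1-yl)-4H-1,3-dioxin-4-one, via lithium dienolate 3 (not isolated)
Conditions: LiN(iPr)2, THF, −78 °C; DMPU, then 2, −78 → −30 °C
Reagents that add atoms: none
Why: LiN(iPr)2 removes a proton from the 6-methyl group to give the cross-conjugated dienolate 3, which should alkylate at its exocyclic γ-carbon with the allylic bromide in the presence of a polar cosolvent (vinylogous enolate alkylation, SN2 at the primary carbon of 2).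

Step 2
Reactants: 5 5-methylhex-4-enoic acid
Product: 6 5-methylhex-4-enoyl chloride
Conditions: (COCl)2, cat. DMF, CH2Cl2, 0 °C → rt; evaporate, use crude
Reagents that add atoms: oxalyl chloride, ClC(=O)C(=O)Cl
Why: DMF-catalysed chlorination with oxalyl chloride (Vilsmeier-type activation) should give the acid chloride with only gaseous by-products, and the trisubstituted alkene is not expected to react between 0 °C and room temperature.

Step 3
Reactants: 4 2,2-dimethyl-6-(4-methylpent-3-en-1-yl)-4H-1,3-dioxin-4-one; 6 5-methylhex-4-enoyl chloride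
Product: 8 6-(2,10-dimethyl-6-oxoundeca-2,9-dien-5-yl)-2,2-dimethyl-4H-1,3-dioxin-4-one, via lithium dienolate 7 (not isolated)
Conditions: 4 (2 equiv), LiN(SiMe3)2 (2 equiv), THF, −78 °C; then 6 (1 equiv), −78 °C; aq NH4Cl
Reagents that add atoms: none
Why: Dienolate 7 should react with the acid chloride at its exocyclic γ-carbon as the parent dioxinone dienolate does (vinylogous crossed Claisen acylation), while the second equivalent of 7 takes up the acidic proton of the new keto-dioxinone and so prevents a second acylation.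

Step 4
Reactants: 9 3-(4-hydroxyphenyl)propanoic acid (phloretic acid)
Product: 11 3-[4-(triisopropylsilyloxy)phenyl]propanoic acid, via triisopropylsilyl ester 10 (not isolated)
Conditions: iPr3SiCl (2.2 equiv), imidazole, DMF, rt; then AcOH–THF–H2O, rt
Reagents that add atoms: triisopropylsilyl chloride, CC(C)[Si](Cl)(C(C)C)C(C)C
Why: Imidazole-promoted silylation covers both the phenol and the acid, and mild aqueous acid then cleaves only the far more labile silyl ester of 10, leaving the hindered aryl silyl ether (silylation followed by selective silyl ester hydrolysis).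

Step 5
Reactants: 11 3-[4-(triisopropylsilyloxy)phenyl]propanoic acid
Product: 13 N-methoxy-N-methyl-3-[4-(triisopropylsilyloxy)phenyl]propanamide, via acyl imidazole 12 (not isolated)
Conditions: N,N'-carbonyldiimidazole, CH2Cl2, rt; then MeNH(OMe)·HCl, rt
Reagents that add atoms: N,O-dimethylhydroxylamine hydrochloride, CNOC.Cl
Why: Carbonyldiimidazole converts the acid into acyl imidazole 12, which is aminolysed by N,O-dimethylhydroxylamine to the Weinreb amide (amide formation through an acyl imidazole), and the aryl silyl ether is inert to these conditions.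

Step 6
Reactants: 8 6-(2,10-dimethyl-6-oxoundeca-2,9-dien-5-yl)-2,2-dimethyl-4H-1,3-dioxin-4-one; 13 N-methoxy-N-methyl-3-[4-(triisopropylsilyloxy)phenyl]propanamide
Product: 15 2,2-dimethyl-6-{2-methyl-7-(3-methylbut-2-en-1-yl)-6,8-dioxo-10-[4-(triisopropylsilyloxy)phenyl]dec-2-en-5-yl}-4H-1,3-dioxin-4-one, via dilithium bis-enolate 14 (not isolated)
Conditions: LiN(iPr)2 (2.3 equiv), THF, −78 → −40 °C; then 13, −78 → −20 °C; aq NH4Cl; use crude
Reagents that add atoms: none
Why: LiN(iPr)2 removes first the doubly activated C–H between ring and ketone and then an α′ proton, and dianion 14 should react at its more basic terminal enolate carbon with the Weinreb amide, whose chelated tetrahedral adduct persists until the quench and so stops the reaction at mono-acylation (Claisen-type γ-acylation of a 1,3-dicarbonyl dianion, as used to make diketo-dioxinones).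

Step 7
Reactants: 15 diketo-dioxinone (name as in step 6)
Product: 17 2-(trimethylsilyl)ethyl 4,6-bis(3-methylbut-2-en-1-yl)-3,5,7-trioxo-9-[4-(triisopropylsilyloxy)phenyl]nonanoate, via acylketene 16 (not isolated)
Conditions: Me3SiCH2CH2OH (5 equiv), toluene, 110 °C; evaporate, use crude
Reagents that add atoms: 2-(trimethylsilyl)ethanol, C[Si](C)(C)CCO
Why: At 110 °C the dioxinone loses acetone by a retro-hetero-Diels–Alder reaction to give acylketene 16, which the excess alcohol should capture faster than an enol oxygen of the chain can (dioxinone thermolysis with ketene trapping to a β-keto ester), under neutral conditions that spare the silyl ether and the prenyl groups.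

Step 8
Reactants: 17 2-(trimethylsilyl)ethyl 4,6-bis(3-methylbut-2-en-1-yl)-3,5,7-trioxo-9-[4-(triisopropylsilyloxy)phenyl]nonanoate
Product: 19 2-(trimethylsilyl)ethyl 2,4-dihydroxy-3,5-bis(3-methylbut-2-en-1-yl)-6-{2-[4-(triisopropylsilyloxy)phenyl]ethyl}benzoate, via aldol carbinol 18 (not isolated)
Conditions: Cs2CO3 (3 equiv), THF, 0 °C → rt; then AcOH, 0 °C
Reagents that add atoms: none
Why: Cs2CO3 deprotonates the C2 methylene of the β-keto ester, the only doubly activated carbon that carries no alkyl group, and this enolate adds to the C7 carbonyl, making the bond that becomes C1–C6 of ring A and giving carbinol 18. The closure is a 6-(enolendo)-exo-trig aldol, the mode known from base-induced cyclization of 3,5,7-trioxo esters to resorcylates (orsellinate-type biomimetic polyketide cyclization), here applied to a chain with two extra C-substituents. E1cB loss of water from 18 and enolization of the C3 and C5 ketones, each of which keeps one hydrogen on the neighbouring prenyl-bearing carbon, give the benzene ring and make the sequence irreversible. No stereocentre remains in the product, since every stereocentre of 17 and 18 becomes an aromatic carbon. The step needs C-aldol closure to win over Claisen closure (C6 onto the ester carbonyl), lactonization to a 2-pyranone and dehydration to a 4-pyranone: the prenyl group on C6 makes the Claisen adduct a quaternary, non-aromatizable triketone that can only revert, the aprotic carbonate medium contains no nucleophile for ester exchange or retro-Claisen cleavage, and acid is added only after the ring has closed. C8 is activated by a single carbonyl and is not deprotonated by carbonate, so the alternative C8-to-C3 aldol should not compete.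

Step 9
Reactants: 19 2-(trimethylsilyl)ethyl 2,4-dihydroxy-3,5-bis(3-methylbut-2-en-1-yl)-6-{2-[4-(triisopropylsilyloxy)phenyl]ethyl}benzoate
Product: 20 2-(trimethylsilyl)ethyl 2-hydroxy-3,5-bis(3-methylbut-2-en-1-yl)-6-{2-[4-(triisopropylsilyloxy)phenyl]ethyl}-4-{[2-(trimethylsilyl)ethoxy]methoxy}benzoate
Conditions: Me3SiCH2CH2OCH2Cl (1.1 equiv), iPr2NEt, CH2Cl2, 0 °C → rt
Reagents that add atoms: 2-(trimethylsilyl)ethoxymethyl chloride, C[Si](C)(C)CCOCCl
Why: With an amine base only the free and more acidic 4-hydroxyl para to the ester should be alkylated by the reactive chloromethyl ether, because the 2-hydroxyl is tied up in a hydrogen bond to the ester carbonyl (chemoselective Williamson-type O-alkylation of a resorcylate).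

Step 10
Reactants: 20 SEM ether (name as in step 9)
Product: 21 2-(trimethylsilyl)ethyl 2-methoxy-3,5-bis(3-methylbut-2-en-1-yl)-6-{2-[4-(triisopropylsilyloxy)phenyl]ethyl}-4-{[2-(trimethylsilyl)ethoxy]methoxy}benzoate
Conditions: MeI, K2CO3, dry acetone, 50 °C
Reagents that add atoms: iodomethane, CI
Why: The chelated 2-hydroxyl is now the only acidic site and should be O-methylated by iodomethane and carbonate on warming (Williamson ether synthesis), while the ester has no α-hydrogen and the aryl silyl ether, SEM ether and silylethyl ester are stable to anhydrous K2CO3.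

Step 11
Reactants: 21 methyl ether (name as in step 10)
Product: 22 4-hydroxy-6-[2-(4-hydroxyphenyl)ethyl]-2-methoxy-3,5-bis(3-methylbut-2-en-1-yl)benzoic acid
Conditions: Bu4NF (6 equiv), THF–DMPU, rt → 50 °C; then cold 0.5 M HCl to pH 3–4
Reagents that add atoms: none
Why: Fluoride attacks all three silicon centres, cleaving the aryl silyl ether directly and fragmenting the silylethyl ester (to carboxylate and ethene) and the SEM ether (to phenoxide, ethene and formaldehyde) by fluoride-induced desilylation and β-elimination, and cold, mild acidification should then give the free acid without chroman formation or decarboxylation.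

**Compound list**

1 | 2,2,6-trimethyl-4H-1,3-dioxin-4-one | CC1=CC(=O)OC(C)(C)O1 | starting material
2 | prenyl bromide (1-bromo-3-methylbut-2-ene) | CC(C)=CCBr | starting material
3 | lithium 2,2-dimethyl-6-methylidene-6H-1,3-dioxin-4-olate (dienolate of 1, formed in the flask) | C=C1C=C(O[Li])OC(C)(C)O1 | intermediate
4 | 2,2-dimethyl-6-(4-methylpent-3-en-1-yl)-4H-1,3-dioxin-4-one | CC(C)=CCCC1=CC(=O)OC(C)(C)O1 | intermediate
5 | 5-methylhex-4-enoic acid | CC(C)=CCCC(=O)O | starting material
6 | 5-methylhex-4-enoyl chloride | CC(C)=CCCC(=O)Cl | intermediate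
7 | lithium 2,2-dimethyl-6-(4-methylpent-3-en-1-ylidene)-6H-1,3-dioxin-4-olate (dienolate of 4, formed in the flask) | CC(C)=CCC=C1C=C(O[Li])OC(C)(C)O1 | intermediate
8 | 6-(2,10-dimethyl-6-oxoundeca-2,9-dien-5-yl)-2,2-dimethyl-4H-1,3-dioxin-4-one (racemic) | CC(C)=CCCC(=O)C(CC=C(C)C)C1=CC(=O)OC(C)(C)O1 | intermediate
9 | 3-(4-hydroxyphenyl)propanoic acid (phloretic acid) | OC(=O)CCc1ccc(O)cc1 | starting material
10 | triisopropylsilyl 3-[4-(triisopropylsilyloxy)phenyl]propanoate (formed in the flask) | CC(C)[Si](OC(=O)CCc1ccc(O[Si](C(C)C)(C(C)C)C(C)C)cc1)(C(C)C)C(C)C | intermediate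
11 | 3-[4-(triisopropylsilyloxy)phenyl]propanoic acid | OC(=O)CCc1ccc(O[Si](C(C)C)(C(C)C)C(C)C)cc1 | intermediate
12 | 1-(imidazol-1-yl)-3-[4-(triisopropylsilyloxy)phenyl]propan-1-one (acyl imidazole, formed in the flask) | O=C(CCc1ccc(O[Si](C(C)C)(C(C)C)C(C)C)cc1)n1ccnc1 | intermediate
13 | N-methoxy-N-methyl-3-[4-(triisopropylsilyloxy)phenyl]propanamide | CON(C)C(=O)CCc1ccc(O[Si](C(C)C)(C(C)C)C(C)C)cc1 | intermediate
14 | dilithium bis-enolate of 8 (dioxinone dienolate plus α′ ketone enolate, formed in the flask) | CC(C)=CCC=C(O[Li])C(CC=C(C)C)=C1C=C(O[Li])OC(C)(C)O1 | intermediate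
15 | 2,2-dimethyl-6-{2-methyl-7-(3-methylbut-2-en-1-yl)-6,8-dioxo-10-[4-(triisopropylsilyloxy)phenyl]dec-2-en-5-yl}-4H-1,3-dioxin-4-one (diastereomer mixture) | CC(C)=CCC(C(=O)CCc1ccc(O[Si](C(C)C)(C(C)C)C(C)C)cc1)C(=O)C(CC=C(C)C)C1=CC(=O)OC(C)(C)O1 | intermediate
16 | acylketene 4,6-bis(3-methylbut-2-en-1-yl)-9-[4-(triisopropylsilyloxy)phenyl]non-1-ene-1,3,5,7-tetrone (formed in the flask) | O=C=CC(=O)C(CC=C(C)C)C(=O)C(CC=C(C)C)C(=O)CCc1ccc(O[Si](C(C)C)(C(C)C)C(C)C)cc1 | intermediate
17 | 2-(trimethylsilyl)ethyl 4,6-bis(3-methylbut-2-en-1-yl)-3,5,7-trioxo-9-[4-(triisopropylsilyloxy)phenyl]nonanoate (diastereomer and tautomer mixture) | C[Si](C)(C)CCOC(=O)CC(=O)C(CC=C(C)C)C(=O)C(CC=C(C)C)C(=O)CCc1ccc(O[Si](C(C)C)(C(C)C)C(C)C)cc1 | intermediate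
18 | 2-(trimethylsilyl)ethyl 2-hydroxy-3,5-bis(3-methylbut-2-en-1-yl)-4,6-dioxo-2-{2-[4-(triisopropylsilyloxy)phenyl]ethyl}cyclohexane-1-carboxylate (aldol carbinol, formed in the flask) | C[Si](C)(C)CCOC(=O)C1C(=O)C(CC=C(C)C)C(=O)C(CC=C(C)C)C1(O)CCc1ccc(O[Si](C(C)C)(C(C)C)C(C)C)cc1 | intermediate
19 | 2-(trimethylsilyl)ethyl 2,4-dihydroxy-3,5-bis(3-methylbut-2-en-1-yl)-6-{2-[4-(triisopropylsilyloxy)phenyl]ethyl}benzoate | C[Si](C)(C)CCOC(=O)c1c(O)c(CC=C(C)C)c(O)c(CC=C(C)C)c1CCc1ccc(O[Si](C(C)C)(C(C)C)C(C)C)cc1 | intermediate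
20 | 2-(trimethylsilyl)ethyl 2-hydroxy-3,5-bis(3-methylbut-2-en-1-yl)-6-{2-[4-(triisopropylsilyloxy)phenyl]ethyl}-4-{[2-(trimethylsilyl)ethoxy]methoxy}benzoate | C[Si](C)(C)CCOC(=O)c1c(O)c(CC=C(C)C)c(OCOCC[Si](C)(C)C)c(CC=C(C)C)c1CCc1ccc(O[Si](C(C)C)(C(C)C)C(C)C)cc1 | intermediate
21 | 2-(trimethylsilyl)ethyl 2-methoxy-3,5-bis(3-methylbut-2-en-1-yl)-6-{2-[4-(triisopropylsilyloxy)phenyl]ethyl}-4-{[2-(trimethylsilyl)ethoxy]methoxy}benzoate | C[Si](C)(C)CCOC(=O)c1c(OC)c(CC=C(C)C)c(OCOCC[Si](C)(C)C)c(CC=C(C)C)c1CCc1ccc(O[Si](C(C)C)(C(C)C)C(C)C)cc1 | intermediate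
22 | 4-hydroxy-6-[2-(4-hydroxyphenyl)ethyl]-2-methoxy-3,5-bis(3-methylbut-2-en-1-yl)benzoic acid | COc1c(CC=C(C)C)c(O)c(CC=C(C)C)c(CCc2ccc(O)cc2)c1C(=O)O | target

**Step count**

Total: 11 steps. Longest linear sequence: 8 steps (steps 1, 3, 6, 7, 8, 9, 10, 11).

**Steps most likely to fail**

Step 8 (key cyclization). The twice α-branched triketone may fragment by retro-Claisen cleavage, or an enol oxygen may close onto the ester or a ketone to give a pyranone, before the hindered C2-to-C7 carbon–carbon closure takes place. Fallback: the ring is closed while the dioxinone is still intact, which removes the ester leaving group and holds the nucleophilic carbon in place. Setting out from 15, Et3N in CH2Cl2 at rt (amine-mediated cycloaromatization of a diketo-dioxinone) should give 7-hydroxy-2,2-dimethyl-6,8-bis(3-methylbut-2-en-1-yl)-5-{2-[4-(triisopropylsilyloxy)phenyl]ethyl}-4H-1,3-benzodioxin-4-one F1. Its single free hydroxyl is then alkylated with Me3SiCH2CH2OCH2Cl and iPr2NEt to give the SEM ether 2,2-dimethyl-6,8-bis(3-methylbut-2-en-1-yl)-5-{2-[4-(triisopropylsilyloxy)phenyl]ethyl}-7-{[2-(trimethylsilyl)ethoxy]methoxy}-4H-1,3-benzodioxin-4-one F2. Lithium 2-(trimethylsilyl)ethoxide (from the alcohol and LiN(SiMe3)2) in THF at 0 °C opens the acetonide lactone by transesterification with loss of acetone. This comes back to the route at 20 and also removes the selectivity question of step 9.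

Step 6 (dianion acylation). Dianion formation may be incomplete and C-acylation at the secondary enolate carbon slow, so that proton transfer from the Weinreb amide or base-induced loss of its N-methoxy group takes over. Fallback: the carbon–carbon bond is made by an aldol addition and the oxidation level adjusted afterwards. Setting out from 13, iBu2AlH in THF at −78 °C gives 3-[4-(triisopropylsilyloxy)phenyl]propanal F3. Dianion 14, made from 8 as in step 6, adds to this aldehyde at −78 °C to give the β-hydroxy ketone 6-{8-hydroxy-2-methyl-7-(3-methylbut-2-en-1-yl)-6-oxo-10-[4-(triisopropylsilyloxy)phenyl]dec-2-en-5-yl}-2,2-dimethyl-4H-1,3-dioxin-4-one F4. Dess–Martin periodinane buffered with NaHCO3 in CH2Cl2 oxidizes it to the 1,3-diketone, which comes back to the route at 15.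

Step 3 (first acylation). Acylation may occur at oxygen or at ring carbon C5 in place of the hindered, now secondary, exocyclic γ-carbon, and the product may be acylated a second time. Fallback: vinylogous aldol addition followed by oxidation, the γ-selective reaction of dioxinone dienolates with aldehydes. Setting out from 6, LiAlH(OtBu)3 in THF at −78 °C gives 5-methylhex-4-enal F5. Dienolate 7, made from 4 with LiN(iPr)2, adds to it at −78 °C through its γ-carbon to give 6-(6-hydroxy-2,10-dimethylundeca-2,9-dien-5-yl)-2,2-dimethyl-4H-1,3-dioxin-4-one F6. Dess–Martin periodinane oxidation then comes back to the route at 8.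

**Further compounds**

F1 | step 8 | 7-hydroxy-2,2-dimethyl-6,8-bis(3-methylbut-2-en-1-yl)-5-{2-[4-(triisopropylsilyloxy)phenyl]ethyl}-4H-1,3-benzodioxin-4-one | CC1(C)OC(=O)c2c(CCc3ccc(O[Si](C(C)C)(C(C)C)C(C)C)cc3)c(CC=C(C)C)c(O)c(CC=C(C)C)c2O1
F2 | step 8 | 2,2-dimethyl-6,8-bis(3-methylbut-2-en-1-yl)-5-{2-[4-(triisopropylsilyloxy)phenyl]ethyl}-7-{[2-(trimethylsilyl)ethoxy]methoxy}-4H-1,3-benzodioxin-4-one | CC1(C)OC(=O)c2c(CCc3ccc(O[Si](C(C)C)(C(C)C)C(C)C)cc3)c(CC=C(C)C)c(OCOCC[Si](C)(C)C)c(CC=C(C)C)c2O1
F3 | step 6 | 3-[4-(triisopropylsilyloxy)phenyl]propanal | O=CCCc1ccc(O[Si](C(C)C)(C(C)C)C(C)C)cc1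
F4 | step 6 | 6-{8-hydroxy-2-methyl-7-(3-methylbut-2-en-1-yl)-6-oxo-10-[4-(triisopropylsilyloxy)phenyl]dec-2-en-5-yl}-2,2-dimethyl-4H-1,3-dioxin-4-one (diastereomer mixture) | CC(C)=CCC(C(O)CCc1ccc(O[Si](C(C)C)(C(C)C)C(C)C)cc1)C(=O)C(CC=C(C)C)C1=CC(=O)OC(C)(C)O1
F5 | step 3 | 5-methylhex-4-enal | CC(C)=CCCC=O
F6 | step 3 | 6-(6-hydroxy-2,10-dimethylundeca-2,9-dien-5-yl)-2,2-dimethyl-4H-1,3-dioxin-4-one (diastereomer mixture) | CC(C)=CCCC(O)C(CC=C(C)C)C1=CC(=O)OC(C)(C)O1
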